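The target is cut at the C–C bond joining its two chain alkenes and, in the eastern half, at the O–C bond of the central furan (ring B: oxygen B1, B2 carrying the inter-furan CH2, B3, B4 carrying the side chain, B5). Because B2 bears an arylmethyl group and B4 a carbon chain, ring B maps onto a (Z)-2-en-4-yn-1-ol whose alkyne ends in furan ring A and whose C2 carries the pent-3-ynyl chain. Silver-catalysed cycloisomerisation of this enynol forms B1–B2, closes and aromatises ring B and creates the CH2 bridge in one operation; the surviving 2-alkyne then serves the hydrozirconation–Negishi union with the (S)-tetronate iodide.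

Key step: step 11

Assumption: compounds 1, 3, 4, 15, 16, 20 and 21 are taken as purchasable; ring A is the terminal furan, ring B the central furan and ring C the tetronic acid.

Fragment A (tetronate iodide), steps 1–7

Step 1
Reactants: 1 4-hydroxy-3-methylfuran-2(5H)-one (3-methyltetronic acid)
Product: 2 4-methoxy-3-methylfuran-2(5H)-one
Conditions: Me2SO4, K2CO3, acetone, reflux
Reagents that add atoms: dimethyl sulfate, COS(=O)(=O)OC
Why: Williamson-type O-methylation of the vinylogous acid under carbonate base should give the 4-methoxy butenolide, the usual protected form of a tetronic acid.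

Step 2
Reactants: 3 (4R)-4-benzyl-3-propanoyl-1,3-oxazolidin-2-one; 4 3-bromoprop-1-yne (propargyl bromide)
Product: 6 (4R)-4-benzyl-3-[(2S)-2-methylpent-4-ynoyl]-1,3-oxazolidin-2-one, via sodium Z-enolate 5 (not isolated)
Conditions: NaN(SiMe3)2, THF, −78 °C; then 4 (80 wt% in toluene), −78 to −40 °C
Reagents that add atoms: none
Why: Evans asymmetric alkylation, in which the chelated sodium (Z)-enolate is attacked by the propargylic bromide on the face away from the benzyl group of the (R)-auxiliary, sets the (S)-methyl stereocentre that is the only stereocentre of the target.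

Step 3
Reactants: 6 (4R)-4-benzyl-3-[(2S)-2-methylpent-4-ynoyl]-1,3-oxazolidin-2-one
Product: 7 (2S)-2-methylpent-4-yn-1-ol
Conditions: LiBH4, H2O (1 equiv), Et2O, 0 °C
Reagents that add atoms: none
Why: Reductive cleavage of the N-acyl oxazolidinone by LiBH4 attacks the exocyclic carbonyl selectively and leaves the α-stereocentre and the terminal alkyne untouched (the product is volatile and is concentrated with care).

Step 4
Reactants: 7 (2S)-2-methylpent-4-yn-1-ol
Product: 9 (2S,4E)-5-iodo-2-methylpent-4-en-1-ol, via alkenylzirconocene zirconium alkoxide 8 (not isolated)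
Conditions: Cp2Zr(H)Cl (2.3 equiv), THF, 0 °C to rt; then I2, 0 °C
Reagents that add atoms: iodine, II
Why: Hydrozirconation–iodination, in which the first equivalent of hydride caps the hydroxyl as its zirconium alkoxide, the second adds syn to the terminal alkyne with zirconium at the terminal carbon, and iodinolysis with retention gives the (E)-iodoalkene.

Step 5
Reactants: 9 (2S,4E)-5-iodo-2-methylpent-4-en-1-ol
Product: 10 (2S,4E)-5-iodo-2-methylpent-4-enal
Conditions: Dess–Martin periodinane, CH2Cl2, 0 °C to rt; used at once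
Reagents that add atoms: none
Why: Dess–Martin oxidation converts the primary alcohol into the aldehyde without base, which should keep the α-methyl stereocentre from epimerising and leaves the alkenyl iodide intact.

Step 6
Reactants: 2 4-methoxy-3-methylfuran-2(5H)-one; 10 (2S,4E)-5-iodo-2-methylpent-4-enal
Product: 12 5-[(2S,4E)-1-hydroxy-5-iodo-2-methylpent-4-en-1-yl]-4-methoxy-3-methylfuran-2(5H)-one (mixture of carbinol/ring diastereomers), via lithium furanolate 11 (not isolated)
Conditions: 2, LiN(i-Pr)2, THF, −78 °C; then 10, −78 °C; AcOH quench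
Reagents that add atoms: none
Why: Vinylogous aldol addition, in which LiN(i-Pr)2 removes the C5 proton of the methyl tetronate to give an aromatic 2-furanolate that adds through C5 to the aldehyde at −78 °C faster than the aldehyde enolises, the two new stereocentres being erased in step 7.

Step 7
Reactants: 12 5-[(2S,4E)-1-hydroxy-5-iodo-2-methylpent-4-en-1-yl]-4-methoxy-3-methylfuran-2(5H)-one
Product: 14 (5Z)-5-[(2S,4E)-5-iodo-2-methylpent-4-en-1-ylidene]-4-methoxy-3-methylfuran-2(5H)-one, via mesylate 13 (not isolated)
Conditions: MsCl, Et3N, CH2Cl2, 0 °C; then DBU, 0 °C to rt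
Reagents that add atoms: none
Why: Mesylation followed by E1cB elimination through the furanolate should give the conjugated 5-ylidene tetronate as the Z isomer, because the E isomer would press the branched chain against the 4-methoxy group (allylic 1,3-strain).

Fragment B (bis-furan alkyne), steps 8–11

Step 8
Reactants: 15 5-bromopent-2-yne; 16 prop-2-yn-1-ol (propargyl alcohol)
Product: 19 (2Z)-3-iodo-2-(pent-3-yn-1-yl)prop-2-en-1-ol, via pent-3-yn-1-ylmagnesium bromide 17 (not isolated), via cyclic alkenylmagnesium alkoxide 18 (not isolated)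
Conditions: 15 (2.5 equiv), Mg, THF, 40 °C; then 16, CuI (10 mol%), THF, −10 °C to rt; then I2, −40 to 0 °C
Reagents that add atoms: iodine, II
Why: Copper-catalysed anti-carbomagnesiation of the propargylic alkoxide delivers the alkyl group to C2 and magnesium to C3 inside a five-membered chelate, so that iodinolysis with retention places iodine cis to the hydroxymethyl group (Z).

Step 9
Reactants: 20 3-bromofuran; 21 ethynyltrimethylsilane
Product: 22 3-[(trimethylsilyl)ethynyl]furan
Conditions: PdCl2(PPh3)2 (2 mol%), CuI (4 mol%), Et3N, 60 °C, sealed vessel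
Reagents that add atoms: none
Why: Sonogashira coupling of the heteroaryl bromide with the silyl-capped alkyne, the silyl group preventing double coupling and giving a product that is easier to handle than volatile 3-ethynylfuran.

Step 10
Reactants: 22 3-[(trimethylsilyl)ethynyl]furan; 19 (2Z)-3-iodo-2-(pent-3-yn-1-yl)prop-2-en-1-ol
Product: 24 (2Z)-5-(furan-3-yl)-2-(pent-3-yn-1-yl)pent-2-en-4-yn-1-ol, via 3-ethynylfuran 23 (not isolated)
Conditions: Pd(PPh3)4 (3 mol%), CuI (6 mol%), Bu4NF (1.1 equiv), Et3N, THF, rt, degassed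
Reagents that add atoms: none
Why: Fluoride removes the silyl group in the flask and the liberated terminal alkyne enters a Sonogashira coupling with the alkenyl iodide, which retains the Z geometry and tolerates the free hydroxyl.

Step 11
Reactants: 24 (2Z)-5-(furan-3-yl)-2-(pent-3-yn-1-yl)pent-2-en-4-yn-1-ol
Product: 26 2-(furan-3-ylmethyl)-4-(pent-3-yn-1-yl)furan, via alkylidene dihydrofuran 25 (not isolated)
Conditions: AgNO3 (10 wt% on silica gel, 0.2 equiv), hexanes–CH2Cl2, rt, dark
Reagents that add atoms: none
Why: Monovalent silver coordinates the furyl-substituted alkyne, the cis-disposed primary hydroxyl adds anti to the proximal alkyne carbon, protodemetalation gives the 2-alkylidene-2,5-dihydrofuran 25, and a shift of a ring CH2 hydrogen to the exocyclic carbon aromatises it to 26. The closest known reaction type is the silver-catalysed cycloisomerisation of β-alkynyl allylic alcohols ((Z)-2-en-4-yn-1-ols) to furans on AgNO3-impregnated silica. Ring B is closed in the 5-exo-dig mode by formation of the O–C bond B1–B2, and the distal alkyne carbon becomes the CH2 between rings A and B. No stereocentre is created. The step needs exo rather than 6-endo attack and a choice between two alkynes: the Z geometry fixed in step 8 holds the oxygen within reach of the proximal carbon of the conjugated alkyne only, whereas the isolated 2-alkyne has no nucleophile in range and silver, unlike gold catalysts, is not expected to start furan–alkyne reactions. The gain in aromatic stabilisation should make the isomerisation irreversible.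

Union and end game, steps 12–13

Step 12
Reactants: 26 2-(furan-3-ylmethyl)-4-(pent-3-yn-1-yl)furan; 14 (5Z)-5-[(2S,4E)-5-iodo-2-methylpent-4-en-1-ylidene]-4-methoxy-3-methylfuran-2(5H)-one
Product: 29 (5Z)-5-{(2S,4E,6E)-9-[5-(furan-3-ylmethyl)furan-3-yl]-2,6-dimethylnona-4,6-dien-1-ylidene}-4-methoxy-3-methylfuran-2(5H)-one, via alkenylzirconocene chloride 27 (not isolated), via alkenylzinc chloride 28 (not isolated)
Conditions: 26 (1.3 equiv), Cp2Zr(H)Cl (1.7 equiv), THF, 50 °C; then ZnCl2, THF, 0 °C; then 14 (1.0 equiv), Pd(PPh3)4 (5 mol%), rt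
Reagents that add atoms: none
Why: Hydrozirconation–Negishi coupling, in which syn addition of Zr–H, equilibrated at 50 °C by the small excess of hydride, puts zirconium on the less hindered methyl-bearing alkyne carbon, and transmetalation to zinc followed by coupling under zerovalent palladium with retention at both partners gives the (E,E)-diene.

Step 13
Reactants: 29 (5Z)-5-{(2S,4E,6E)-9-[5-(furan-3-ylmethyl)furan-3-yl]-2,6-dimethylnona-4,6-dien-1-ylidene}-4-methoxy-3-methylfuran-2(5H)-one
Product: 31 (5Z)-5-{(2S,4E,6E)-9-[5-(furan-3-ylmethyl)furan-3-yl]-2,6-dimethylnona-4,6-dien-1-ylidene}-4-hydroxy-3-methylfuran-2(5H)-one (target), via lithium tetronate 30 (not isolated)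
Conditions: LiCl, DMF, 90 °C; then cold 0.5 M HCl to pH 3
Reagents that add atoms: none
Why: SN2 O-demethylation of the vinylogous methyl ester by chloride (Krapcho-type dealkylation) expels the stabilised tetronate anion, a weak base that should not endanger the allylic stereocentre, and brief cold acidification frees the tetronic acid.

Compound list
1 | 4-hydroxy-3-methylfuran-2(5H)-one (3-methyltetronic acid) | CC1=C(O)COC1=O | starting material
2 | 4-methoxy-3-methylfuran-2(5H)-one | COC1=C(C)C(=O)OC1 | intermediate
3 | (4R)-4-benzyl-3-propanoyl-1,3-oxazolidin-2-one | CCC(=O)N1[C@H](Cc2ccccc2)COC1=O | starting material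
4 | 3-bromoprop-1-yne (propargyl bromide) | C#CCBr | starting material
5 | sodium (1Z)-1-[(4R)-4-benzyl-2-oxo-1,3-oxazolidin-3-yl]prop-1-en-1-olate | C/C=C(\O[Na])N1[C@H](Cc2ccccc2)COC1=O | intermediate
6 | (4R)-4-benzyl-3-[(2S)-2-methylpent-4-ynoyl]-1,3-oxazolidin-2-one | O=C([C@@H](C)CC#C)N1[C@H](Cc2ccccc2)COC1=O | intermediate
7 | (2S)-2-methylpent-4-yn-1-ol | OC[C@@H](C)CC#C | intermediate
8 | O-zirconated (E)-alkenylzirconocene chloride from 7 (Cp2ZrCl on oxygen and on the terminal alkene carbon) | Cl[Zr](OC[C@@H](C)C/C=C/[Zr](Cl)(C1C=CC=C1)C1C=CC=C1)(C1C=CC=C1)C1C=CC=C1 | intermediate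
9 | (2S,4E)-5-iodo-2-methylpent-4-en-1-ol | OC[C@@H](C)C/C=C/I | intermediate
10 | (2S,4E)-5-iodo-2-methylpent-4-enal | O=C[C@@H](C)C/C=C/I | intermediate
11 | lithium 4-methoxy-3-methylfuran-2-olate | COC1=COC(O[Li])=C1C | intermediate
12 | 5-[(2S,4E)-1-hydroxy-5-iodo-2-methylpent-4-en-1-yl]-4-methoxy-3-methylfuran-2(5H)-one (diastereomer mixture at ring C5 and the carbinol carbon) | COC1=C(C)C(=O)OC1C(O)[C@@H](C)C/C=C/I | intermediate
13 | methanesulfonate of 12 | COC1=C(C)C(=O)OC1C(OS(C)(=O)=O)[C@@H](C)C/C=C/I | intermediate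
14 | (5Z)-5-[(2S,4E)-5-iodo-2-methylpent-4-en-1-ylidene]-4-methoxy-3-methylfuran-2(5H)-one | CC1=C(OC)/C(=C/[C@@H](C)C/C=C/I)OC1=O | intermediate
15 | 5-bromopent-2-yne | CC#CCCBr | starting material
16 | prop-2-yn-1-ol (propargyl alcohol) | C#CCO | starting material
17 | pent-3-yn-1-ylmagnesium bromide | CC#CCC[Mg]Br | intermediate
18 | 4-(pent-3-yn-1-yl)-2,5-dihydro-1,2-oxamagnesole (cyclic (Z)-alkenylmagnesium alkoxide) | CC#CCCC1=C[Mg]OC1 | intermediate
19 | (2Z)-3-iodo-2-(pent-3-yn-1-yl)prop-2-en-1-ol | OC/C(CCC#CC)=C\I | intermediate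
20 | 3-bromofuran | Brc1ccoc1 | starting material
21 | ethynyltrimethylsilane | C#C[Si](C)(C)C | starting material
22 | 3-[(trimethylsilyl)ethynyl]furan | C[Si](C)(C)C#Cc1ccoc1 | intermediate
23 | 3-ethynylfuran | C#Cc1ccoc1 | intermediate
24 | (2Z)-5-(furan-3-yl)-2-(pent-3-yn-1-yl)pent-2-en-4-yn-1-ol | OC/C(CCC#CC)=C\C#Cc1ccoc1 | intermediate
25 | (2Z)-2-(furan-3-ylmethylidene)-4-(pent-3-yn-1-yl)-2,5-dihydrofuran | CC#CCCC1=C/C(=C/c2ccoc2)OC1 | intermediate
26 | 2-(furan-3-ylmethyl)-4-(pent-3-yn-1-yl)furan | CC#CCCc1coc(Cc2ccoc2)c1 | intermediate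
27 | chloridobis(cyclopentadienyl){(2E)-5-[5-(furan-3-ylmethyl)furan-3-yl]pent-2-en-2-yl}zirconium | C/C(=C\CCc1coc(Cc2ccoc2)c1)[Zr](Cl)(C1C=CC=C1)C1C=CC=C1 | intermediate
28 | chlorido{(2E)-5-[5-(furan-3-ylmethyl)furan-3-yl]pent-2-en-2-yl}zinc | C/C(=C\CCc1coc(Cc2ccoc2)c1)[Zn]Cl | intermediate
29 | (5Z)-5-{(2S,4E,6E)-9-[5-(furan-3-ylmethyl)furan-3-yl]-2,6-dimethylnona-4,6-dien-1-ylidene}-4-methoxy-3-methylfuran-2(5H)-one | CC1=C(OC)/C(=C/[C@@H](C)C/C=C/C(C)=C/CCc2coc(Cc3ccoc3)c2)OC1=O | intermediate
30 | lithium tetronate of 31 | CC1=C(O[Li])/C(=C/[C@@H](C)C/C=C/C(C)=C/CCc2coc(Cc3ccoc3)c2)OC1=O | intermediate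
31 | (5Z)-5-{(2S,4E,6E)-9-[5-(furan-3-ylmethyl)furan-3-yl]-2,6-dimethylnona-4,6-dien-1-ylidene}-4-hydroxy-3-methylfuran-2(5H)-one | CC1=C(O)/C(=C/[C@@H](C)C/C=C/C(C)=C/CCc2coc(Cc3ccoc3)c2)OC1=O | target

Total step count: 13.
Longest linear sequence: 8 steps (3 to 31 through steps 2, 3, 4, 5, 6, 7, 12 and 13).

Steps most likely to fail

Step 11. The cyclisation may stop at enol ether 25 without the proton shift, or the Lewis-acidic silver surface may start oligomerisation of the electron-rich furans before aromatisation is complete. The fallback assembles ring B by cross-coupling instead of ring closure; it sets out from bromide 15 and returns at 26. Commercial 3-(bromomethyl)furan (BrCc1ccoc1) is converted with zinc dust and LiCl in THF into (furan-3-ylmethyl)zinc bromide F1. Under Pd(PPh3)4 this should couple with commercial 2,4-dibromofuran (Brc1coc(Br)c1) at the more reactive C–Br bond next to oxygen to give 4-bromo-2-(furan-3-ylmethyl)furan F2. Bromide 15 is turned by zinc insertion (Zn, LiCl, THF, 50 °C) into pent-3-yn-1-ylzinc bromide F3, and a second Negishi coupling of F2 with F3 under Pd(OAc)2/SPhos should deliver 26.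

Step 12. Regiocontrol of the Zr–H addition to the unsymmetrical alkyne may be incomplete, with zirconium partly on the CH2-bearing carbon and an isomeric diene that is hard to remove; unconsumed Cp2Zr(H)Cl may also transfer hydride to iodide 14. The fallback goes stepwise through an isolated iodide; it sets out from 26 and returns at 28. Alkenylzirconocene 27 is quenched with I2 at 0 °C to give 2-(furan-3-ylmethyl)-4-[(3E)-4-iodopent-3-en-1-yl]furan F4, which can be freed from its regioisomer by preparative chromatography. Iodine–lithium exchange with t-BuLi (2 equiv, Et2O, −78 °C) should give, with retention, (2Z)-{5-[5-(furan-3-ylmethyl)furan-3-yl]pent-2-en-2-yl}lithium F5. ZnCl2 converts F5 into 28 in the absence of any hydride, so that 14 can be used in a 1:1 ratio.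

Step 13. The SN2 demethylation may be slow at a temperature the polyene tolerates, with geometric isomerisation of the ylidene or diene and acid damage to the furans on work-up. The fallback deprotects before the union; it sets out from 14 and returns at 30. LiCl in DMF at 90 °C is applied to the robust iodide 14 to give, after acidification, (5Z)-4-hydroxy-5-[(2S,4E)-5-iodo-2-methylpent-4-en-1-ylidene]-3-methylfuran-2(5H)-one F6. LiN(SiMe3)2 (1 equiv, THF, −78 °C) turns it into lithium (5Z)-5-[(2S,4E)-5-iodo-2-methylpent-4-en-1-ylidene]-4-methyl-2-oxo-2,5-dihydrofuran-3-olate F7 (the lithium tetronate of F6). F7 is coupled with 28 under Pd(PPh3)4 as in step 12 to give 30, and the cold acidic work-up of step 13 then releases 31 without the coupled product ever being heated.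

Further compounds
F1 | step 11 | (furan-3-ylmethyl)zinc bromide | Br[Zn]Cc1ccoc1
F2 | step 11 | 4-bromo-2-(furan-3-ylmethyl)furan | Brc1coc(Cc2ccoc2)c1
F3 | step 11 | pent-3-yn-1-ylzinc bromide | CC#CCC[Zn]Br
F4 | step 12 | 2-(furan-3-ylmethyl)-4-[(3E)-4-iodopent-3-en-1-yl]furan | C/C(I)=C\CCc1coc(Cc2ccoc2)c1
F5 | step 12 | (2Z)-{5-[5-(furan-3-ylmethyl)furan-3-yl]pent-2-en-2-yl}lithium | C/C([Li])=C\CCc1coc(Cc2ccoc2)c1
F6 | step 13 | (5Z)-4-hydroxy-5-[(2S,4E)-5-iodo-2-methylpent-4-en-1-ylidene]-3-methylfuran-2(5H)-one | CC1=C(O)/C(=C/[C@@H](C)C/C=C/I)OC1=O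
F7 | step 13 | lithium (5Z)-5-[(2S,4E)-5-iodo-2-methylpent-4-en-1-ylidene]-4-methyl-2-oxo-2,5-dihydrofuran-3-olate | CC1=C(O[Li])/C(=C/[C@@H](C)C/C=C/I)OC1=O
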